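A direct plan would build an isoflavone and reduce it. Persulfate hydroxylation of 2'-hydroxy-3',4'-dimethoxyacetophenone would give hydroquinone A1. After benzylation, condensation with the benzylated ring B aldehyde would give flavanone A2, a hypervalent iodine oxidant would shift the aryl group from C2 to C3 (isoflavone A3), and asymmetric transfer hydrogenation would give isoflavan-4-ol A4, whose C4 oxygen would go by hydrogenolysis. Its weakest steps would be:
- the persulfate para-hydroxylation, because of low conversion and over-oxidation of an electron-rich phenol;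
- the oxidative aryl shift, because flavone formation competes and the migrating ring is hindered;
- the removal of the C4 oxygen, because it takes three stages through a pterocarpan for an oxygen the target lacks.

The new route cuts ring C at C4–C4a and O1–C2 together. O1 and the 6-OH are para on ring A, so ring A is a latent 2,3-dimethoxybenzene-1,4-diol whose two free positions are equivalent. Condensing it with a 2-arylacrolein that carries ring B and C2–C3–C4 should give, through a boron-templated ortho-hydroxyalkylation, an ortho-quinone methide and an oxa-6π electrocyclisation, the complete isoflav-3-ene skeleton with the 6-OH free, in one operation. No arene is oxidised, no aryl group migrates and C4 never bears oxygen; a single iridium-catalysed hydrogenation of C3=C4 then sets the only stereocentre.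

Key step: step 3

Remark: 2,3-dimethoxybenzene-1,4-diol and 2-bromo-3,3-diethoxyprop-1-ene are taken as catalogue compounds; the diol is handled under argon.
Remark: the enantiomer of the ligand in step 4 is chosen to deliver hydrogen to the face of C3=C4 that gives 3S.

Step 1
Reactants: 1 2,3-dimethoxyphenol
Product: 2 1,2-dimethoxy-3-(methoxymethoxy)benzene
Conditions: NaH (1.2 equiv), MOMCl (1.2 equiv), THF, 0 °C to rt
Reagents that add atoms: chloromethyl methyl ether, COCCl
Why: Williamson etherification of the sodium phenoxide, which masks the future 2'-OH as an acetal that is also the directing group for the metalation in step 2.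

Step 2
Reactants: 2 1,2-dimethoxy-3-(methoxymethoxy)benzene; 3 2-bromo-3,3-diethoxyprop-1-ene
Product: 6 1-(3,3-diethoxyprop-1-en-2-yl)-3,4-dimethoxy-2-(methoxymethoxy)benzene, via aryllithium 4 (not isolated), via arylzinc chloride 5 (not isolated)
Conditions: n-BuLi (1.1 equiv), THF, 0 °C, 1 h; ZnCl2 (1.2 equiv), 0 °C to rt; then 3 (0.9 equiv), Pd(PPh3)4 (3 mol %), THF, 55 °C
Reagents that add atoms: none
Why: Directed ortho-metalation followed by Negishi coupling, in which the MOM acetal chelates lithium so that the C–H next to it is removed, zinc tames the anion, and zerovalent palladium joins the arylzinc to the vinyl bromide by oxidative addition, transmetalation and reductive elimination while the diethyl acetal keeps the aldehyde inert to both organometallics.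

Step 3 (key step)
Reactants: 6 1-(3,3-diethoxyprop-1-en-2-yl)-3,4-dimethoxy-2-(methoxymethoxy)benzene; 7 2,3-dimethoxybenzene-1,4-diol
Product: 11 3-[3,4-dimethoxy-2-(methoxymethoxy)phenyl]-7,8-dimethoxy-2H-chromen-6-ol, via 2-arylprop-2-enal 8 (not isolated), via 4H-1,3,2-benzodioxaborinine 9 (not isolated), via ortho-quinone methide 10 (not isolated)
Conditions: pyridinium p-toluenesulfonate (10 mol %), acetone–H2O 9:1, rt; solvent exchange; then 7 (3 equiv), PhB(OH)2 (1.5 equiv), EtCO2H (0.3 equiv), toluene, reflux with azeotropic removal of water, argon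
Reagents that add atoms: none
Why: Phenylboronic acid-templated chromenylation of a phenol with an α,β-unsaturated aldehyde, the reaction type used for precocene-type 2H-chromenes, here fed with enal 8 that is unmasked from its acetal only in the flask because 2-arylacroleins oligomerise on storage. The boronic acid esterifies a phenolic OH of 7 and binds the aldehyde oxygen, so that the ortho carbon attacks the carbonyl carbon through a six-membered transition state (C4–C4a formed, 1,2- and not 1,4-addition) and the adduct is held as benzodioxaborinine 9. At reflux 9 loses the boron unit by cycloreversion across its allylic-benzylic C–O bond to give ortho-quinone methide 10, a 1-oxatriene whose Z isomer closes ring C by a thermal disrotatory oxa-6π electrocyclisation (O1–C2 formed) that restores the aromaticity of ring A. No stereocentre is formed, since C3 stays sp2 and the carbinol centre of 9 is lost in 10. Regiochemistry on ring A needs no control because the two free positions of 7 are exchanged by its twofold axis, O- versus C-attack is decided by the boron template, ring B cannot compete because its phenol is the MOM ether, and a second annulation at C5 of 11 is held back by the excess of 7.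

Step 4
Reactants: 11 3-[3,4-dimethoxy-2-(methoxymethoxy)phenyl]-7,8-dimethoxy-2H-chromen-6-ol
Product: 12 (3S)-3-[3,4-dimethoxy-2-(methoxymethoxy)phenyl]-7,8-dimethoxy-3,4-dihydro-2H-chromen-6-ol
Conditions: H2 (50 bar), (cycloocta-1,5-diene)[4-tert-butyl-2-(2-diphenylphosphanylphenyl)-4,5-dihydro-1,3-oxazole]iridium tetrakis[3,5-bis(trifluoromethyl)phenyl]borate (2 mol %, the enantiomer that gives 12), CH2Cl2, rt, 24 h; recrystallise
Reagents that add atoms: none
Why: Iridium-catalysed asymmetric hydrogenation of an unfunctionalised trisubstituted aryl alkene, a reaction type established for 3-aryl-2H-chromenes, in which the cationic iridium dihydride with its chiral P,N ligand binds one face of C3=C4 and adds H2 syn, so that the ligand alone fixes C3 as S while C4 becomes CH2 and nothing else in the molecule is reducible.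

Step 5
Reactants: 12 (3S)-3-[3,4-dimethoxy-2-(methoxymethoxy)phenyl]-7,8-dimethoxy-3,4-dihydro-2H-chromen-6-ol
Product: 13 (3S)-3-(2-hydroxy-3,4-dimethoxyphenyl)-7,8-dimethoxy-3,4-dihydro-2H-chromen-6-ol (target)
Conditions: HCl (3 M in MeOH), 40 °C, 2 h, argon
Reagents that add atoms: none
Why: Acid-catalysed transacetalisation of the MOM ether to dimethoxymethane, which frees the 2'-OH without touching the aryl methyl ethers, the chroman ether or any bond to C3.

Compound list
1 | 2,3-dimethoxyphenol | COc1cccc(O)c1OC | starting material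
2 | 1,2-dimethoxy-3-(methoxymethoxy)benzene | COCOc1cccc(OC)c1OC | intermediate
3 | 2-bromo-3,3-diethoxyprop-1-ene | CCOC(OCC)C(Br)=C | starting material
4 | [3,4-dimethoxy-2-(methoxymethoxy)phenyl]lithium | [Li]c1ccc(OC)c(OC)c1OCOC | intermediate
5 | chloro[3,4-dimethoxy-2-(methoxymethoxy)phenyl]zinc | Cl[Zn]c1ccc(OC)c(OC)c1OCOC | intermediate
6 | 1-(3,3-diethoxyprop-1-en-2-yl)-3,4-dimethoxy-2-(methoxymethoxy)benzene | CCOC(OCC)C(=C)c1ccc(OC)c(OC)c1OCOC | intermediate
7 | 2,3-dimethoxybenzene-1,4-diol | COc1c(O)ccc(O)c1OC | starting material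
8 | 2-[3,4-dimethoxy-2-(methoxymethoxy)phenyl]prop-2-enal | C=C(C=O)c1ccc(OC)c(OC)c1OCOC | intermediate
9 | rac-4-{1-[3,4-dimethoxy-2-(methoxymethoxy)phenyl]ethenyl}-7,8-dimethoxy-2-phenyl-4H-1,3,2-benzodioxaborinin-6-ol | C=C(C1OB(c2ccccc2)Oc2c1cc(O)c(OC)c2OC)c1ccc(OC)c(OC)c1OCOC | intermediate
10 | (6Z)-6-{2-[3,4-dimethoxy-2-(methoxymethoxy)phenyl]prop-2-en-1-ylidene}-4-hydroxy-2,3-dimethoxycyclohexa-2,4-dien-1-one | C=C(/C=C1/C=C(O)C(OC)=C(OC)C1=O)c1ccc(OC)c(OC)c1OCOC | intermediate
11 | 3-[3,4-dimethoxy-2-(methoxymethoxy)phenyl]-7,8-dimethoxy-2H-chromen-6-ol | COCOc1c(C2=Cc3cc(O)c(OC)c(OC)c3OC2)ccc(OC)c1OC | intermediate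
12 | (3S)-3-[3,4-dimethoxy-2-(methoxymethoxy)phenyl]-7,8-dimethoxy-3,4-dihydro-2H-chromen-6-ol | COc1ccc([C@H]2COc3c(cc(O)c(OC)c3OC)C2)c(OCOC)c1OC | intermediate
13 | (3S)-3-(2-hydroxy-3,4-dimethoxyphenyl)-7,8-dimethoxy-3,4-dihydro-2H-chromen-6-ol | COc1ccc([C@H]2COc3c(cc(O)c(OC)c3OC)C2)c(O)c1OC | target

Total step count: 5. Longest linear sequence: 5 steps (1 to 13).

Steps most likely to fail

1. Step 3 (key step). The enal may oligomerise before the boron template captures it, its CH2 terminus may be attacked in a conjugate sense, or the product phenol may be annulated a second time at C5. The fallback replaces the one-pot annulation by stepwise C-allylation and a redox-triggered closure; it sets out from 8 and returns at 11. Luche reduction (NaBH4, CeCl3·7H2O, MeOH, 0 °C) should give the allylic alcohol 2-[3,4-dimethoxy-2-(methoxymethoxy)phenyl]prop-2-en-1-ol F1. Mitsunobu etherification (PPh3, DIAD, THF) with an excess of 7 should give the mono-ether 4-({2-[3,4-dimethoxy-2-(methoxymethoxy)phenyl]prop-2-en-1-yl}oxy)-2,3-dimethoxyphenol F2. Aromatic Claisen rearrangement (N,N-diethylaniline, 190 °C) should move the allyl group to the only free ortho carbon and give 5-{2-[3,4-dimethoxy-2-(methoxymethoxy)phenyl]prop-2-en-1-yl}-2,3-dimethoxybenzene-1,4-diol F3. Oxidation (Ag2O, Et2O) should give the quinone 5-{2-[3,4-dimethoxy-2-(methoxymethoxy)phenyl]prop-2-en-1-yl}-2,3-dimethoxycyclohexa-2,5-diene-1,4-dione F4. Et3N in refluxing toluene should tautomerise F4 to 10, which closes to 11.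

2. Step 4. Enantioface discrimination may be poor, because ring B is twisted by its two ortho substituents and its acetal oxygens can bind iridium, and the free phenol may slow the catalyst. The fallback uses resolution in place of asymmetric catalysis; it sets out from 11 and returns at 12. Hydrogenation over 10% Pd/C (H2, 1 atm, EtOAc) should give the racemate rac-3-[3,4-dimethoxy-2-(methoxymethoxy)phenyl]-7,8-dimethoxy-3,4-dihydro-2H-chromen-6-ol F5, which would be resolved by preparative supercritical-fluid chromatography on a cellulose tris(3,5-dimethylphenylcarbamate) phase to give 12.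

3. Step 2. Transmetalation and reductive elimination may be slow for an arylzinc with two ortho substituents, so that protodemetalation wins. The fallback uses one-carbon homologation and methylenation in place of cross-coupling; it sets out from 4 and returns at 8. Quenching 4 with DMF should give 3,4-dimethoxy-2-(methoxymethoxy)benzaldehyde F6. Wittig reaction with the ylide from (methoxymethyl)triphenylphosphonium chloride and KOtBu (THF, 0 °C) should give the enol ether 3,4-dimethoxy-1-(2-methoxyethenyl)-2-(methoxymethoxy)benzene F7 as an E/Z mixture. Mild hydrolysis (aqueous HCO2H, THF, 0 °C) should give [3,4-dimethoxy-2-(methoxymethoxy)phenyl]acetaldehyde F8. α-Methylenation (aqueous CH2O, pyrrolidine, EtCO2H, i-PrOH, 45 °C) should give enal 8, which enters step 3 at its second stage.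

Further compounds
F1 | step 3 | 2-[3,4-dimethoxy-2-(methoxymethoxy)phenyl]prop-2-en-1-ol | C=C(CO)c1ccc(OC)c(OC)c1OCOC
F2 | step 3 | 4-({2-[3,4-dimethoxy-2-(methoxymethoxy)phenyl]prop-2-en-1-yl}oxy)-2,3-dimethoxyphenol | C=C(COc1ccc(O)c(OC)c1OC)c1ccc(OC)c(OC)c1OCOC
F3 | step 3 | 5-{2-[3,4-dimethoxy-2-(methoxymethoxy)phenyl]prop-2-en-1-yl}-2,3-dimethoxybenzene-1,4-diol | C=C(Cc1cc(O)c(OC)c(OC)c1O)c1ccc(OC)c(OC)c1OCOC
F4 | step 3 | 5-{2-[3,4-dimethoxy-2-(methoxymethoxy)phenyl]prop-2-en-1-yl}-2,3-dimethoxycyclohexa-2,5-diene-1,4-dione | C=C(CC1=CC(=O)C(OC)=C(OC)C1=O)c1ccc(OC)c(OC)c1OCOC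
F5 | step 4 | rac-3-[3,4-dimethoxy-2-(methoxymethoxy)phenyl]-7,8-dimethoxy-3,4-dihydro-2H-chromen-6-ol | COc1ccc(C2COc3c(cc(O)c(OC)c3OC)C2)c(OCOC)c1OC
F6 | step 2 | 3,4-dimethoxy-2-(methoxymethoxy)benzaldehyde | O=Cc1ccc(OC)c(OC)c1OCOC
F7 | step 2 | 3,4-dimethoxy-1-(2-methoxyethenyl)-2-(methoxymethoxy)benzene (E/Z mixture) | COC=Cc1ccc(OC)c(OC)c1OCOC
F8 | step 2 | [3,4-dimethoxy-2-(methoxymethoxy)phenyl]acetaldehyde | O=CCc1ccc(OC)c(OC)c1OCOC
A1 | direct plan | 2',5'-dihydroxy-3',4'-dimethoxyacetophenone | CC(=O)c1cc(O)c(OC)c(OC)c1O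
A2 | direct plan | rac-6-(benzyloxy)-2-[2-(benzyloxy)-3,4-dimethoxyphenyl]-7,8-dimethoxychroman-4-one | O=C1CC(c2ccc(OC)c(OC)c2OCc2ccccc2)Oc2c1cc(OCc1ccccc1)c(OC)c2OC
A3 | direct plan | 6-(benzyloxy)-3-[2-(benzyloxy)-3,4-dimethoxyphenyl]-7,8-dimethoxy-4H-chromen-4-one | O=c1c(-c2ccc(OC)c(OC)c2OCc2ccccc2)coc2c1cc(OCc1ccccc1)c(OC)c2OC
A4 | direct plan | (3S,4S)-6-(benzyloxy)-3-[2-(benzyloxy)-3,4-dimethoxyphenyl]-7,8-dimethoxychroman-4-ol | COc1ccc([C@H]2COc3c(cc(OCc4ccccc4)c(OC)c3OC)[C@H]2O)c(OCc2ccccc2)c1OC
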